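**Strategy.** Ring A of the upper flavan is cut from pyran ring C at both of its ortho bonds, O1–C8a and C4a–C4, and enters as an aryne. The precursor is an (S)-β-hydroxy ketone whose carbinol carbon (future C2) carries ring B and whose carbonyl carbon (future C4) carries C8 of protected epiafzelechin. In one operation its alkoxide oxygen arylates one aryne carbon and the aryl anion closes onto the ketone, giving the chroman-4-ol. The step exploits the ortho placement of O1 and C4 on ring A and their 1,3-spacing across C2–C3. A bromine at C5 steers the aryne regiochemistry and leaves in the final hydrogenolysis, after ionic hydrogenation has set C4.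

Key step: step 8

Remark: (−)-epiafzelechin (1) and the β-keto ester 4 are taken as catalogue compounds; atom numbers are flavan numbers of the upper unit (O1, C2, C3, C4, C4a, C5–C8, C8a).

Step 1
Reactants: 1 (−)-epiafzelechin
Product: 2 (2R,3R)-3,5,7-tris(benzyloxy)-2-[4-(benzyloxy)phenyl]chroman (tetra-O-benzylepiafzelechin)
Conditions: NaH (5 equiv), BnBr (5 equiv), DMF, −10 °C to rt
Reagents that add atoms: benzyl bromide, BrCc1ccccc1
Why: Williamson etherification of the three phenols and the C3 alcohol should proceed without touching a stereocentre, since the phenoxides are capped at low temperature before base-induced opening at C2 can occur.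

Step 2
Reactants: 2 tetra-O-benzylepiafzelechin
Product: 3 (2R,3R)-3,5,7-tris(benzyloxy)-2-[4-(benzyloxy)phenyl]-8-bromochroman
Conditions: NBS (1.0 equiv), CH2Cl2, −78 °C to rt
Reagents that add atoms: N-bromosuccinimide, O=C1CCC(=O)N1Br
Why: Electrophilic aromatic bromination of 5,7-dibenzyloxyflavans should occur at C8, the more nucleophilic of the two free positions of the phloroglucinol ring.

Step 3
Reactants: 4 ethyl 3-[4-(benzyloxy)phenyl]-3-oxopropanoate
Product: 5 ethyl (S)-3-[4-(benzyloxy)phenyl]-3-hydroxypropanoate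
Conditions: RuCl[(S,S)-TsDPEN](p-cymene) (cat.), HCO2H–Et3N (5:2), 30 °C
Reagents that add atoms: none
Why: Noyori asymmetric transfer hydrogenation of the aryl ketone should deliver hydride to its Re face under control of the (S,S)-diamine ligand, setting the S carbinol centre that becomes C2, with the benzyl ether inert to the homogeneous catalyst.

Step 4
Reactants: 5 ethyl (S)-3-[4-(benzyloxy)phenyl]-3-hydroxypropanoate
Product: 6 (S)-3-[4-(benzyloxy)phenyl]-3-hydroxy-N-methoxy-N-methylpropanamide
Conditions: MeNH(OMe)·HCl, i-PrMgCl (excess), THF, −20 to 0 °C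
Reagents that add atoms: N,O-dimethylhydroxylamine hydrochloride, Cl.CNOC
Why: Aminolysis of the ester by the magnesium amide (Weinreb amide formation) should tolerate the free hydroxyl as its magnesium alkoxide and leave the carbinol centre untouched.

Step 5
Reactants: 3 8-bromo-tetra-O-benzylepiafzelechin; 6 (S)-hydroxy Weinreb amide
Product: 9 (S)-3-[4-(benzyloxy)phenyl]-3-hydroxy-1-[(2R,3R)-3,5,7-tris(benzyloxy)-2-(4-(benzyloxy)phenyl)chroman-8-yl]propan-1-one, via 8-lithio arene 7 (not isolated), via chloromagnesium alkoxide 8 (not isolated)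
Conditions: 3, n-BuLi, THF, −78 °C; 6, i-PrMgCl (1.0 equiv), THF, −40 °C, added to the aryllithium; −78 to 0 °C; aq NH4Cl
Reagents that add atoms: none
Why: Bromine–lithium exchange followed by Weinreb ketone synthesis should stop at the ketone through the chelated tetrahedral intermediate, the hydroxyl being masked as an alkoxide that resists β-elimination, so the C8–carbonyl bond is made regiospecifically and no stereocentre changes.

Step 6
Reactants: 10 4-(benzyloxy)phenol
Product: 11 4-(benzyloxy)-2,6-dibromophenol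
Conditions: NBS (2.1 equiv), i-Pr2NH (cat.), CH2Cl2, 0 °C to rt
Reagents that add atoms: N-bromosuccinimide, O=C1CCC(=O)N1Br
Why: Amine-catalysed electrophilic bromination should be directed to both positions ortho to the free hydroxyl, the para position being blocked.

Step 7
Reactants: 11 4-(benzyloxy)-2,6-dibromophenol
Product: 14 4-(benzyloxy)-2-bromo-6-(trimethylsilyl)phenyl trifluoromethanesulfonate, via dibromoaryl silyl ether 12 (not isolated), via lithium silylphenoxide 13 (not isolated)
Conditions: HMDS, THF, 70 °C, evaporate; n-BuLi (1.0 equiv), THF, −100 to −80 °C; Tf2O, −100 °C to rt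
Reagents that add atoms: hexamethyldisilazane, C[Si](C)(C)N[Si](C)(C)C; trifluoromethanesulfonic anhydride, O=S(=O)(OS(=O)(=O)C(F)(F)F)C(F)(F)F
Why: O-silylation, exchange of one of the two equivalent bromines, and retro-Brook 1,3-migration of silicon from oxygen to carbon should give the ortho-silyl phenoxide, which is trapped as the triflate while the second bromine stays meta to the lithiated carbon and is therefore safe.

Step 8
Reactants: 9 (S)-β-hydroxy ketone; 14 ortho-silylaryl triflate
Product: 16 (2S)-7-(benzyloxy)-2-[4-(benzyloxy)phenyl]-5-bromo-4-[(2R,3R)-3,5,7-tris(benzyloxy)-2-(4-(benzyloxy)phenyl)chroman-8-yl]chroman-4-ol (both C4 epimers), via 5-benzyloxy-3-bromobenzyne 15 (not isolated)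
Conditions: 14 (1.5 equiv, slow addition), CsF (3 equiv), MeCN–THF (1:1), 0 °C to rt
Reagents that add atoms: none
Why: Proposed new method: fluoride should unmask aryne 15 from 14, the fluoride-activated C2 hydroxyl of 9 should add to the aryne carbon remote from bromine (future C8a), and the aryl anion thus formed next to bromine (future C4a) should attack the ketone carbon (future C4). The closest known reaction type is the aryne annulation of ortho-hydroxyaryl carbonyl compounds (salicylates to xanthones, ortho-hydroxychalcones to xanthenes), extended here from a phenoxide to an aliphatic secondary alkoxide with a ketone in the 1,3-position. Ring C closes by 6-exo-trig addition of the aryl carbanion to the carbonyl group, after the intermolecular O1–C8a bond formation. C2 keeps its S configuration because its C–O bond is never broken, and the new carbinol centre C4 forms without control, which is harmless because step 9 planarises it. The step needs regioselective attack on the unsymmetrical aryne, secured by the inductively withdrawing bromine beside one aryne carbon (attack at the distal carbon, charge next to bromine), and O- over C-arylation, secured because CsF hydrogen-bonds the alcohol but hardly enolises the hindered di-ortho-substituted aryl ketone. The six-membered ring closure is relied on to outrun protonation of the aryl anion, loss of bromide from it, and retro-aldol cleavage.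

Step 9
Reactants: 16 4-aryl-5-bromochroman-4-ol
Product: 17 (2S,4R)-7-(benzyloxy)-2-[4-(benzyloxy)phenyl]-5-bromo-4-[(2R,3R)-3,5,7-tris(benzyloxy)-2-(4-(benzyloxy)phenyl)chroman-8-yl]chroman (2,4-cis; the C4 descriptor is R only because bromine raises the priority of ring A)
Conditions: Et3SiH (5 equiv), TFA, CH2Cl2, −78 to −20 °C
Reagents that add atoms: none
Why: Ionic hydrogenation should ionise the tertiary bis-benzylic alcohol to a C4 cation stabilised by O1 (ortho) and the 7-benzyloxy group (para) of ring A, and hydride should enter axially on the face of H2 of the half-chair that holds ring B equatorial, placing the epiafzelechin unit cis to ring B under control of C2.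

Step 10
Reactants: 17 hexabenzyl 5-bromo biflavan
Product: 18 (2S,4S)-2-(4-hydroxyphenyl)-4-[(2R,3R)-3,5,7-trihydroxy-2-(4-hydroxyphenyl)chroman-8-yl]chroman-7-ol (target)
Conditions: H2 (1 atm), Pd(OH)2/C, NaOAc, THF–MeOH, rt
Reagents that add atoms: none
Why: Catalytic hydrogenolysis should cleave the six benzyl ethers and the C5–Br bond in one operation, while the cyclic benzylic C2–O bonds and all four stereocentres are left intact, as is usual for benzylated oligoflavans.

**Compound list**

1 | (−)-epiafzelechin, (2R,3R)-2-(4-hydroxyphenyl)chroman-3,5,7-triol | Oc1cc(O)c2c(c1)O[C@H](c1ccc(O)cc1)[C@H](O)C2 | starting material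
2 | (2R,3R)-3,5,7-tris(benzyloxy)-2-[4-(benzyloxy)phenyl]chroman | C(c1ccccc1)Oc1cc(OCc2ccccc2)c2c(c1)O[C@H](c1ccc(OCc3ccccc3)cc1)[C@H](OCc1ccccc1)C2 | intermediate
3 | (2R,3R)-3,5,7-tris(benzyloxy)-2-[4-(benzyloxy)phenyl]-8-bromochroman | Brc1c(OCc2ccccc2)cc(OCc2ccccc2)c2c1O[C@H](c1ccc(OCc3ccccc3)cc1)[C@H](OCc1ccccc1)C2 | intermediate
4 | ethyl 3-[4-(benzyloxy)phenyl]-3-oxopropanoate | CCOC(=O)CC(=O)c1ccc(OCc2ccccc2)cc1 | starting material
5 | ethyl (S)-3-[4-(benzyloxy)phenyl]-3-hydroxypropanoate | CCOC(=O)C[C@H](O)c1ccc(OCc2ccccc2)cc1 | intermediate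
6 | (S)-3-[4-(benzyloxy)phenyl]-3-hydroxy-N-methoxy-N-methylpropanamide | CON(C)C(=O)C[C@H](O)c1ccc(OCc2ccccc2)cc1 | intermediate
7 | 8-lithio derivative of 2 (aryllithium from 3) | [Li]c1c(OCc2ccccc2)cc(OCc2ccccc2)c2c1O[C@H](c1ccc(OCc3ccccc3)cc1)[C@H](OCc1ccccc1)C2 | intermediate
8 | chloromagnesium alkoxide of 6 | CON(C)C(=O)C[C@H](O[Mg]Cl)c1ccc(OCc2ccccc2)cc1 | intermediate
9 | (S)-3-[4-(benzyloxy)phenyl]-3-hydroxy-1-[(2R,3R)-3,5,7-tris(benzyloxy)-2-(4-(benzyloxy)phenyl)chroman-8-yl]propan-1-one | O=C(C[C@H](O)c1ccc(OCc2ccccc2)cc1)c1c(OCc2ccccc2)cc(OCc2ccccc2)c2c1O[C@H](c1ccc(OCc3ccccc3)cc1)[C@H](OCc1ccccc1)C2 | intermediate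
10 | 4-(benzyloxy)phenol | Oc1ccc(OCc2ccccc2)cc1 | starting material
11 | 4-(benzyloxy)-2,6-dibromophenol | Oc1c(Br)cc(OCc2ccccc2)cc1Br | intermediate
12 | [4-(benzyloxy)-2,6-dibromophenoxy]trimethylsilane | C[Si](C)(C)Oc1c(Br)cc(OCc2ccccc2)cc1Br | intermediate
13 | lithium 4-(benzyloxy)-2-bromo-6-(trimethylsilyl)phenoxide | [Li]Oc1c(Br)cc(OCc2ccccc2)cc1[Si](C)(C)C | intermediate
14 | 4-(benzyloxy)-2-bromo-6-(trimethylsilyl)phenyl trifluoromethanesulfonate | FC(F)(F)S(=O)(=O)Oc1c(Br)cc(OCc2ccccc2)cc1[Si](C)(C)C | intermediate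
15 | 5-(benzyloxy)-3-bromobenzyne | BrC1=CC(OCc2ccccc2)=CC#C1 | intermediate
16 | (2S)-7-(benzyloxy)-2-[4-(benzyloxy)phenyl]-5-bromo-4-[(2R,3R)-3,5,7-tris(benzyloxy)-2-(4-(benzyloxy)phenyl)chroman-8-yl]chroman-4-ol, both C4 epimers | C(c1ccccc1)Oc1ccc([C@@H]2CC(O)(c3c(OCc4ccccc4)cc(OCc4ccccc4)c4c3O[C@H](c3ccc(OCc5ccccc5)cc3)[C@H](OCc3ccccc3)C4)c3c(Br)cc(OCc4ccccc4)cc3O2)cc1 | intermediate
17 | (2S,4R)-7-(benzyloxy)-2-[4-(benzyloxy)phenyl]-5-bromo-4-[(2R,3R)-3,5,7-tris(benzyloxy)-2-(4-(benzyloxy)phenyl)chroman-8-yl]chroman, 2,4-cis | C(c1ccccc1)Oc1ccc([C@@H]2C[C@H](c3c(OCc4ccccc4)cc(OCc4ccccc4)c4c3O[C@H](c3ccc(OCc5ccccc5)cc3)[C@H](OCc3ccccc3)C4)c3c(Br)cc(OCc4ccccc4)cc3O2)cc1 | intermediate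
18 | (2S,4S)-2-(4-hydroxyphenyl)-4-[(2R,3R)-3,5,7-trihydroxy-2-(4-hydroxyphenyl)chroman-8-yl]chroman-7-ol | Oc1ccc([C@@H]2C[C@H](c3c(O)cc(O)c4c3O[C@H](c3ccc(O)cc3)[C@H](O)C4)c3ccc(O)cc3O2)cc1 | target

**Step count.** Total: 10 steps. Longest linear sequence: 6 steps (steps 1, 2, 5, 8, 9, 10).

**Steps most likely to fail**

1. Step 8. The fluoride may trigger retro-aldol cleavage or dehydration of 9, or the aryl anion may be protonated or lose bromide before it closes onto the hindered ketone. The fallback uses known biomimetic chemistry; it sets out from 1 and comes back at 18. Purchased (S)-liquiritigenin F1 would be reduced with NaBH4 in EtOH to (2S)-2-(4-hydroxyphenyl)chroman-4,7-diol F2. F2 would then be condensed with 1 in dilute aqueous-ethanolic HCl at rt: acid ionisation at C4 followed by Friedel–Crafts attack of the phloroglucinol ring of 1. This should give 18 together with its C6-linked regioisomer and its C4 epimer, to be separated on Sephadex LH-20 and by preparative HPLC.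

2. Step 9. Hydride delivery to the crowded C4 cation, which has bromine peri to C4, may show poor facial selectivity, or the cation may drain into elimination and disproportionation. The fallback sets out from 16 and comes back at 18. Dehydration with Burgess reagent (toluene, 50 °C, non-acidic) should give (2S)-7-(benzyloxy)-2-[4-(benzyloxy)phenyl]-5-bromo-4-[(2R,3R)-3,5,7-tris(benzyloxy)-2-(4-(benzyloxy)phenyl)chroman-8-yl]-2H-chromene F3. Hydrogenation of F3 (H2, Pd(OH)2/C, NaOAc, THF–MeOH) should add hydrogen to C3=C4 on the face opposite ring B, giving the 2,4-cis product, and remove benzyl groups and bromine in the same operation.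

3. Step 5. The hindered, basic aryllithium 7 may deprotonate the α-CH2 of the amide instead of adding, so that 2 is returned. The fallback sets out from 6 (with 7 from 3) and comes back at 9. TBSCl and imidazole should give (S)-3-[4-(benzyloxy)phenyl]-3-[(tert-butyldimethylsilyl)oxy]-N-methoxy-N-methylpropanamide F4. Reduction with i-Bu2AlH at −78 °C should give the more electrophilic (S)-3-[4-(benzyloxy)phenyl]-3-[(tert-butyldimethylsilyl)oxy]propanal F5. Addition of 7 should give the carbinol (3S)-3-[4-(benzyloxy)phenyl]-3-[(tert-butyldimethylsilyl)oxy]-1-[(2R,3R)-3,5,7-tris(benzyloxy)-2-(4-(benzyloxy)phenyl)chroman-8-yl]propan-1-ol F6 as a mixture at the new centre. Dess–Martin oxidation should give the ketone (S)-3-[4-(benzyloxy)phenyl]-3-[(tert-butyldimethylsilyl)oxy]-1-[(2R,3R)-3,5,7-tris(benzyloxy)-2-(4-(benzyloxy)phenyl)chroman-8-yl]propan-1-one F7, and HF·pyridine in THF should release 9.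

**Further compounds**

F1 | step 8 | (S)-liquiritigenin, (2S)-7-hydroxy-2-(4-hydroxyphenyl)chroman-4-one (purchased) | O=C1C[C@@H](c2ccc(O)cc2)Oc2cc(O)ccc12
F2 | step 8 | (2S)-2-(4-hydroxyphenyl)chroman-4,7-diol | OC1C[C@@H](c2ccc(O)cc2)Oc2cc(O)ccc12
F3 | step 9 | (2S)-7-(benzyloxy)-2-[4-(benzyloxy)phenyl]-5-bromo-4-[(2R,3R)-3,5,7-tris(benzyloxy)-2-(4-(benzyloxy)phenyl)chroman-8-yl]-2H-chromene | C(c1ccccc1)Oc1ccc([C@@H]2C=C(c3c(OCc4ccccc4)cc(OCc4ccccc4)c4c3O[C@H](c3ccc(OCc5ccccc5)cc3)[C@H](OCc3ccccc3)C4)c3c(Br)cc(OCc4ccccc4)cc3O2)cc1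
F4 | step 5 | (S)-3-[4-(benzyloxy)phenyl]-3-[(tert-butyldimethylsilyl)oxy]-N-methoxy-N-methylpropanamide | CON(C)C(=O)C[C@H](O[Si](C)(C)C(C)(C)C)c1ccc(OCc2ccccc2)cc1
F5 | step 5 | (S)-3-[4-(benzyloxy)phenyl]-3-[(tert-butyldimethylsilyl)oxy]propanal | O=CC[C@H](O[Si](C)(C)C(C)(C)C)c1ccc(OCc2ccccc2)cc1
F6 | step 5 | (3S)-3-[4-(benzyloxy)phenyl]-3-[(tert-butyldimethylsilyl)oxy]-1-[(2R,3R)-3,5,7-tris(benzyloxy)-2-(4-(benzyloxy)phenyl)chroman-8-yl]propan-1-ol | OC(C[C@H](O[Si](C)(C)C(C)(C)C)c1ccc(OCc2ccccc2)cc1)c1c(OCc2ccccc2)cc(OCc2ccccc2)c2c1O[C@H](c1ccc(OCc3ccccc3)cc1)[C@H](OCc1ccccc1)C2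
F7 | step 5 | (S)-3-[4-(benzyloxy)phenyl]-3-[(tert-butyldimethylsilyl)oxy]-1-[(2R,3R)-3,5,7-tris(benzyloxy)-2-(4-(benzyloxy)phenyl)chroman-8-yl]propan-1-one | O=C(C[C@H](O[Si](C)(C)C(C)(C)C)c1ccc(OCc2ccccc2)cc1)c1c(OCc2ccccc2)cc(OCc2ccccc2)c2c1O[C@H](c1ccc(OCc3ccccc3)cc1)[C@H](OCc1ccccc1)C2
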